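- In a one-step world, a species lost to a reagent in excess falls exponentially, and two readings give its pseudo-first-order constant by the integrated rate law.

- grey: starting complex 0.80 M; incoming ligand 2.8 equiv; run made earlier
- flask: starting complex 0.80 M; incoming ligand 2.00 equiv; time 80 min

grey run (percent of the starting complex charged)

| time / min | complex with one exchanged / % | complex with three exchanged / % |
|---|---|---|
| 6.00 | 26.8 | 1.4 |
| 10.0 | 22.0 | 2.8 |
| 20.0 | 12.9 | 1.5 |
| 30.0 | 9.6 | 1.0 |
| 50.0 | 5.9 | 0.1 |
| 80.0 | 3.9 | 0 |

(each reading ± 0.5 percentage points)

- percent here means starting complex units held: one homo dimer counts as two
- the numbers in the tables scatter with a standard deviation of 0.5 percentage points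
- on the list of suspects stand: starting complex + incoming ligand <-> leaving ligand + complex with one exchanged; complex with one exchanged + incoming ligand <-> leaving ligand + complex with two exchanged; complex with two exchanged + incoming ligand <-> leaving ligand + complex with three exchanged; complex with three exchanged + incoming ligand -> over-reaction product; 2 starting complex -> homo dimer
- no earlier run changes the charge of incoming ligand; that part of a forecast is a guess

* equivalents of incoming ligand to starting complex, everything else as given, that leave most complex with one exchanged at 80 min
* the amount of complex with one exchanged then, in percent of the starting complex charged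
* the amount of complex with one exchanged with the amounts as given

- For whoever takes over: in the grey run, complex with one exchanged falls from 26.8 % at 6.00 min to 3.9 % at 80.0 min, which reads as a mean loss constant of 0.0260 min⁻¹.
- Scaling that constant by the charge of incoming ligand is a guess, as no earlier run changes that charge; it gives 0.0186 min⁻¹ for the flask, and so a mean half-life of complex with one exchanged of 37.3 min.
- If the flask matches the grey reading at 6.00 min, this reckoning expects 6.76 % at 80 min.
- Read the flask on time and add no incoming ligand: the mean half-life is shorter than the run, and on this scaling a larger charge shortens it.
- The forecast says 13 % as charged, on the ground that “less incoming ligand remains after the first exchanges and the second exchange is slower”, and 35 % at 1.2 equiv; the reckoning here expects about half of the forecast's amount as charged.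
- The flask gives 7.32 % as charged, and its best is 10.1 % at 0.973 equiv.

    starting complex + incoming ligand ⇌ leaving ligand + complex with one exchanged (K = 41.0, k = 0.00250 M⁻¹ s⁻¹)
    complex with one exchanged + incoming ligand ⇌ leaving ligand + complex with two exchanged (K = 2.00, k = 0.00120 M⁻¹ s⁻¹)
    complex with two exchanged + incoming ligand ⇌ leaving ligand + complex with three exchanged (K = 31.0, k = 8.30 × 10⁻⁴ M⁻¹ s⁻¹)
    complex with three exchanged + incoming ligand → over-reaction product (k = 0.00940 M⁻¹ s⁻¹)
    2 starting complex → homo dimer (k = 0.00720 M⁻¹ s⁻¹)

- In the flask at 80.0 min, the forward second exchange alone gives complex with one exchanged a half-life of 21 min, shorter than the carried 37.3 min, and the backward turnover of that step amounts to 38 % of the forward one. Complex with one exchanged in the flask falls from 24.1 % at 8.00 min to 7.32 % at 80.0 min, a mean half-life of 41.9 min, and the same flask left until 5.0 h holds 2.57 % of it, a mean half-life from 80 min of 146 min, longer than the carried one, with incoming ligand at 17 % of its charge.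

The earlier runs and the new flask come from a simulation for substances that don't exist; scatter was added.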